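**Plan** (flavanone numbering: O1, C2, C3, C4, C4a, C5–C8, C8a; ring B primed)
1. Retrosynthetic cuts, in order: the 5-O–Si bond (protecting group). Then C2–C3 of ring C, back to a carbene carbon at C3 (stored as CHN2) and the methylene O1–CH2–ring B. Then O1–C2 (phenol plus benzylic alcohol). Last the aryl–allyl bonds C6–prenyl and C2'–geranyl.
2. Forward: rings A and B are bought as arenes. Ring B is geranylated at C2' and ring A is prenylated at C6. The halves are joined through O1, the acetyl CH3 becomes CHN2, and the pyranone ring C is closed last by enantioselective C–H insertion.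
3. Enabling feature: the C2–H bonds are alpha to O1 and benzylic to ring B, whose 4'-OMe stands para to C2, so they are the most hydridic C–H bonds in the molecule. O1 fills the position 1,5 to C3, so only the six-membered closure is open. C4a and C8a are ortho on ring A and hold C3 next to C2.
4. Stereochemistry: C2 is the only stereocentre. It is made from a CH2 group by catalyst-controlled choice between two enantiotopic hydrogens. The E alkene is bought with geranyl bromide.
5. Helpers: the diazo group (lost as N2 in the key step) and a TBS group on 5-OH (removed in the last step).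

Key step: step 6

Assumption: the sense of induction of Rh2(PTTL)4 on 11 cannot be derived with certainty from models. The ligand series that prefers the pro-S hydrogen would be chosen by trial.

Step 1
Reactants: 1 3,4-dimethoxybenzyl alcohol; 2 geranyl bromide
Product: 4 [2-[(2E)-3,7-dimethylocta-2,6-dienyl]-3,4-dimethoxyphenyl]methanol, via C2-lithiated lithium alkoxide 3 (not isolated)
Conditions: n-BuLi (2.2 equiv), Et2O–hexane, 0 °C to rt; CuBr·SMe2 (20 mol %), THF, −30 °C; 2, −30 °C to rt
Reagents that add atoms: n-butyllithium, [Li]CCCC (its lithium stands in 3 only)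
Why: Directed ortho-metalation, in which the lithium alkoxide and the 3-methoxy group together place lithium on the carbon between them, followed by copper-catalysed SN2 allylation of the aryl anion with the primary allylic bromide, which should keep the E geometry and give the linear geranyl arene.

Step 2
Reactants: 5 2',6'-dihydroxy-4'-methoxyacetophenone; 6 prenyl bromide
Product: 7 1-[2,6-dihydroxy-4-methoxy-3-(3-methylbut-2-enyl)phenyl]ethanone
Conditions: KOH (1.1 equiv), H2O–MeOH, 0 °C to rt, 6 (1.0 equiv) added slowly
Reagents that add atoms: none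
Why: C-alkylation of an ambident phloroglucinol-type phenolate in a protic medium, where the two free ring positions of 5 are equivalent by symmetry, so mono-prenylation can give only one C-isomer.

Step 3
Reactants: 4 geranylated benzylic alcohol; 7 prenylated acetophenone
Product: 8 1-[6-[[2-[(2E)-3,7-dimethylocta-2,6-dienyl]-3,4-dimethoxyphenyl]methoxy]-2-hydroxy-4-methoxy-3-(3-methylbut-2-enyl)phenyl]ethanone
Conditions: PPh3, DIAD, THF, 0 °C to rt (4 and 7 in equimolar amounts)
Reagents that add atoms: none
Why: Mitsunobu etherification, which should take the hydroxyl next to the ring C–H because it is less hindered and less firmly hydrogen-bonded (the prenyl group presses its neighbouring OH onto the carbonyl oxygen), while the remaining chelated phenol resists a second alkylation.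

Step 4
Reactants: 8 aryl benzyl ether
Product: 9 1-[2-(tert-butyldimethylsilyloxy)-6-[[2-[(2E)-3,7-dimethylocta-2,6-dienyl]-3,4-dimethoxyphenyl]methoxy]-4-methoxy-3-(3-methylbut-2-enyl)phenyl]ethanone
Conditions: TBSOTf, 2,6-lutidine, CH2Cl2, 0 °C
Reagents that add atoms: tert-butyldimethylsilyl triflate, CC(C)(C)[Si](C)(C)OS(=O)(=O)C(F)(F)F
Why: Silyl triflate silylation of the chelated phenol, which masks an O–H that would otherwise trap the carbene by O–H insertion and uses a group with neither an activated C–H bond nor a nucleophilic oxygen.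

Step 5
Reactants: 9 silyl-protected acetophenone
Product: 11 2-diazo-1-[2-(tert-butyldimethylsilyloxy)-6-[[2-[(2E)-3,7-dimethylocta-2,6-dienyl]-3,4-dimethoxyphenyl]methoxy]-4-methoxy-3-(3-methylbut-2-enyl)phenyl]ethanone, via trifluoroacetyl diketone 10 (not isolated)
Conditions: LiN(SiMe3)2 (1.1 equiv), THF, −78 °C; CF3CO2CH2CF3, −78 °C, 10 min; crude 10, MsN3, Et3N, H2O (1 equiv), MeCN, rt
Reagents that add atoms: 2,2,2-trifluoroethyl trifluoroacetate, FC(F)(F)COC(=O)C(F)(F)F (its CF3CO group stands in 10 only); methanesulfonyl azide, CS(=O)(=O)N=[N+]=[N-]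
Why: Detrifluoroacetylative variant of the Regitz diazo transfer, in which the kinetic lithium enolate is acylated on the unhindered methyl carbon, the sulfonyl azide transfers N2 to the activated methylene, and the trifluoroacetyl group leaves as the N-sulfonyl amide.

Step 6
Reactants: 11 diazoketone
Product: 12 (2S)-5-(tert-butyldimethylsilyloxy)-2-[2-[(2E)-3,7-dimethylocta-2,6-dienyl]-3,4-dimethoxyphenyl]-7-methoxy-6-(3-methylbut-2-enyl)-2,3-dihydrochromen-4-one
Conditions: Rh2(PTTL)4 (dirhodium tetrakis[N-phthaloyl-tert-leucinate], 2 mol %, whichever enantiomer gives (S)-12), 4 Å MS, CH2Cl2, 0 °C, slow addition of 11 at high dilution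
Reagents that add atoms: none
Why: Rh2(PTTL)4 expels N2 from 11 and gives an electrophilic acyl carbene bound to divalent rhodium at C3, which takes one C2–H bond in a concerted but asynchronous, hydride-transfer-like three-centre transition state, so that C3–H and C3–C2 form with retention at C2. The closest known reaction type is the chiral dirhodium carboxylate-catalysed C–H insertion of o-alkoxyaryl diazoketones, which gives 2-substituted chroman-4-ones. Ring C closes in the 1,6-insertion mode through a six-membered chair-like array (C3, C4, C4a, C8a, O1, C2), since the usual five-membered mode is impossible when the atom 1,5 to the carbene carbon is O1 and carries no hydrogen. C2 is set by the catalyst alone: the phthalimide walls of the carboxylate pocket should let the bulky 2-geranyl-3,4-dimethoxyphenyl group point away from the rhodium face in only one of the two diastereomeric arrays, so the catalyst enantiomer chooses which hydrogen is replaced, and (S)-12 should result when it is the pro-S one. The step needs chemoselectivity for this C–H bond over ylide formation at O1 with a Stevens 1,2-shift, over cyclopropanation and over O–H insertion; the charge building at C2 is stabilised by O1 and the para 4'-methoxy group, O1 is a weak donor because its lone pair is shared with the acyl-bearing ring A, the geranyl alkene is reachable only through a ten-membered ring and the prenyl alkene only across a meta bridge, and the 5-OH is silylated. Slow addition at low concentration should keep carbene dimerisation and intermolecular attack on alkenes down.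

Step 7
Reactants: 12 silyl-protected (S)-flavanone
Product: 13 (2S)-2-[2-[(2E)-3,7-dimethylocta-2,6-dienyl]-3,4-dimethoxyphenyl]-5-hydroxy-7-methoxy-6-(3-methylbut-2-enyl)-2,3-dihydrochromen-4-one (target)
Conditions: Bu4NF, AcOH (1:1), THF, 0 °C
Reagents that add atoms: none
Why: Fluoride desilylation buffered with acetic acid, which should remove the labile peri silyl ether quickly while the near-neutral medium avoids the base-induced ring opening to the chalcone that would racemise C2.

**Compound list**
1 | 3,4-dimethoxybenzyl alcohol | COc1ccc(CO)cc1OC | starting material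
2 | geranyl bromide, (2E)-1-bromo-3,7-dimethylocta-2,6-diene | CC(C)=CCC/C(C)=C/CBr | starting material
3 | lithium [2-lithio-3,4-dimethoxyphenyl]methoxide | [Li]OCc1ccc(OC)c(OC)c1[Li] | intermediate
4 | [2-[(2E)-3,7-dimethylocta-2,6-dienyl]-3,4-dimethoxyphenyl]methanol | OCc1ccc(OC)c(OC)c1C/C=C(\C)CCC=C(C)C | intermediate
5 | 2',6'-dihydroxy-4'-methoxyacetophenone | CC(=O)c1c(O)cc(OC)cc1O | starting material
6 | prenyl bromide, 1-bromo-3-methylbut-2-ene | CC(C)=CCBr | starting material
7 | 1-[2,6-dihydroxy-4-methoxy-3-(3-methylbut-2-enyl)phenyl]ethanone | CC(=O)c1c(O)cc(OC)c(CC=C(C)C)c1O | intermediate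
8 | aryl benzyl ether of 7 at the less hindered hydroxyl | CC(=O)c1c(O)c(CC=C(C)C)c(OC)cc1OCc1ccc(OC)c(OC)c1C/C=C(\C)CCC=C(C)C | intermediate
9 | TBS ether of 8 | CC(=O)c1c(O[Si](C)(C)C(C)(C)C)c(CC=C(C)C)c(OC)cc1OCc1ccc(OC)c(OC)c1C/C=C(\C)CCC=C(C)C | intermediate
10 | 4,4,4-trifluoro-1-aryl-butane-1,3-dione derived from 9 | O=C(CC(=O)C(F)(F)F)c1c(O[Si](C)(C)C(C)(C)C)c(CC=C(C)C)c(OC)cc1OCc1ccc(OC)c(OC)c1C/C=C(\C)CCC=C(C)C | intermediate
11 | diazoketone derived from 9 | [N-]=[N+]=CC(=O)c1c(O[Si](C)(C)C(C)(C)C)c(CC=C(C)C)c(OC)cc1OCc1ccc(OC)c(OC)c1C/C=C(\C)CCC=C(C)C | intermediate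
12 | (2S)-5-O-TBS flavanone | COc1cc2c(c(O[Si](C)(C)C(C)(C)C)c1CC=C(C)C)C(=O)C[C@@H](c1ccc(OC)c(OC)c1C/C=C(\C)CCC=C(C)C)O2 | intermediate
13 | CNP0112088.1, (2S)-flavanone | COc1cc2c(c(O)c1CC=C(C)C)C(=O)C[C@@H](c1ccc(OC)c(OC)c1C/C=C(\C)CCC=C(C)C)O2 | target

**Step count:** 7 steps in total. The longest linear sequence is 6 steps (step 1 or step 2, then steps 3 to 7).

**Steps most likely to fail**

Step 6. The carbene may be diverted to O1 (ylide formation and 1,2-shift of the electron-rich benzyl group). The catalyst may also discriminate only weakly between the two enantiotopic hydrogens of an acceptor-only carbene. The fallback avoids the carbene, sets out from 4 and 7, and comes back at 12.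
- Alcohol 4 would be oxidised with MnO2 to 2-geranyl-3,4-dimethoxybenzaldehyde F1.
- Pinnick oxidation (NaClO2, NaH2PO4, excess 2-methylbut-2-ene) would give 2-geranyl-3,4-dimethoxybenzoic acid F2.
- Carbodiimide esterification (EDC, DMAP) with 7 at the less hindered phenol would give the aryl ester F3, and TBSOTf with 2,6-lutidine its silyl ether F4.
- A Baker–Venkataraman shift (LiN(SiMe3)2, THF) would form the same C2–C3 bond and give the 1,3-diketone F5.
- Mild cyclodehydration (catalytic TsOH, toluene) would give the 5-O-TBS flavone F6.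
- Copper hydride asymmetric conjugate reduction would set C2 and deliver 12. The conditions would be Cu(OAc)2, (EtO)2MeSiH, t-BuOH, toluene and the enantiomer of DTBM-SEGPHOS that leads to the S product.

Step 3. Site selectivity between the two phenolic hydroxyls may be poor, and double etherification may occur. The activated benzylic oxyphosphonium salt may also ionise and C-benzylate ring A. The fallback reverses the order of events, sets out from 4 and 5, and comes back at 8.
- Mitsunobu coupling of 4 with the symmetrical diol 5 has no site problem and would give the mono ether F7.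
- O-allylation catalysed by zerovalent palladium (Pd(PPh3)4, tert-butyl 2-methylbut-3-en-2-yl carbonate) would give the 1,1-dimethylallyl aryl ether F8.
- A thermal aromatic Claisen rearrangement (toluene, 110 °C) can reach only the one free ortho carbon, so it would place the prenyl group correctly and give 8. Step 2 then becomes unnecessary.

Step 5. The silyl group may migrate from the phenol oxygen to the neighbouring lithium enolate oxygen. Acylation of the enolate of the twisted, doubly ortho-substituted ketone may also be sluggish. The fallback avoids the lithium enolate and the diazo transfer, sets out from 9, and comes back at 11.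
- Soft enolisation (TBSOTf, Et3N, CH2Cl2) would give the silyl enol ether F9.
- NBS in THF at −78 °C should brominate this most nucleophilic alkene first and give the alpha-bromoketone F10.
- N,N'-ditosylhydrazine with DBU in THF at 0 °C would convert F10 into 11 by N-alkylation and loss of two sulfinate groups.

**Further compounds**
F1 | step 6 | 2-[(2E)-3,7-dimethylocta-2,6-dienyl]-3,4-dimethoxybenzaldehyde | O=Cc1ccc(OC)c(OC)c1C/C=C(\C)CCC=C(C)C
F2 | step 6 | 2-[(2E)-3,7-dimethylocta-2,6-dienyl]-3,4-dimethoxybenzoic acid | OC(=O)c1ccc(OC)c(OC)c1C/C=C(\C)CCC=C(C)C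
F3 | step 6 | 2-acetyl-3-hydroxy-5-methoxy-4-(3-methylbut-2-enyl)phenyl ester of F2 | CC(=O)c1c(O)c(CC=C(C)C)c(OC)cc1OC(=O)c1ccc(OC)c(OC)c1C/C=C(\C)CCC=C(C)C
F4 | step 6 | TBS ether of F3 | CC(=O)c1c(O[Si](C)(C)C(C)(C)C)c(CC=C(C)C)c(OC)cc1OC(=O)c1ccc(OC)c(OC)c1C/C=C(\C)CCC=C(C)C
F5 | step 6 | 1,3-diketone from the aroyl shift of F4 | O=C(CC(=O)c1ccc(OC)c(OC)c1C/C=C(\C)CCC=C(C)C)c1c(O)cc(OC)c(CC=C(C)C)c1O[Si](C)(C)C(C)(C)C
F6 | step 6 | 5-O-TBS flavone | COc1cc2oc(-c3ccc(OC)c(OC)c3C/C=C(\C)CCC=C(C)C)cc(=O)c2c(O[Si](C)(C)C(C)(C)C)c1CC=C(C)C
F7 | step 3 | mono benzyl ether of 5 | CC(=O)c1c(O)cc(OC)cc1OCc1ccc(OC)c(OC)c1C/C=C(\C)CCC=C(C)C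
F8 | step 3 | 1,1-dimethylallyl ether of F7 | CC(=O)c1c(OC(C)(C)C=C)cc(OC)cc1OCc1ccc(OC)c(OC)c1C/C=C(\C)CCC=C(C)C
F9 | step 5 | TBS enol ether of 9 | C=C(O[Si](C)(C)C(C)(C)C)c1c(O[Si](C)(C)C(C)(C)C)c(CC=C(C)C)c(OC)cc1OCc1ccc(OC)c(OC)c1C/C=C(\C)CCC=C(C)C
F10 | step 5 | alpha-bromoketone derived from 9 | O=C(CBr)c1c(O[Si](C)(C)C(C)(C)C)c(CC=C(C)C)c(OC)cc1OCc1ccc(OC)c(OC)c1C/C=C(\C)CCC=C(C)C
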